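**Retrosynthetic overview**
1. Target hydroquinone 8 ⇐ p-quinone 7 by 2 e⁻ reduction (re-aromatisation).
2. Quinone 7 ⇐ the locally C2-symmetric resorcinol dimethyl ether 5 by one desymmetrising oxidative dearomatisation: the ring C–H between chain and OMe becomes C=O, the para C–OMe becomes C=O, the other OMe stays. Either ortho C–H gives the same quinone, so the 2-methoxy-6-alkyl pattern is fixed by symmetry.
3. Ar–CH2 bond of 5 ⇐ 1-bromo-3,5-dimethoxybenzene 3 plus the primary radical from (R)-3-acetoxytetradecanoic acid 2 (Ni-catalysed decarboxylative coupling through NHPI ester 4).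
4. The stereocentre is bought with hydroxy acid 1 and is never a reacting centre.
5. Rings: none is built; the single carbocycle comes from 3, is dearomatised in step 3 and re-aromatised in step 4.

Assumption: (R)-3-hydroxytetradecanoic acid (≥98% ee) and 1-bromo-3,5-dimethoxybenzene are purchased; the target stereocentre is (R).

**Route**

Step 1
Reactants: 1 (R)-3-hydroxytetradecanoic acid
Product: 2 (R)-3-acetoxytetradecanoic acid
Conditions: Ac2O (1.5 equiv), pyridine, DMAP (5 mol %), CH2Cl2, 0 °C → rt; H2O quench, 1 M HCl work-up
Reagents that add atoms: acetic anhydride CC(=O)OC(C)=O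
Why: DMAP-catalysed O-acylation (nucleophilic acyl substitution) of the secondary alcohol, in which the C–O bond at the stereocentre is not broken, so the (R) configuration is retained.

Step 2
Reactants: 2 (R)-3-acetoxytetradecanoic acid; 3 1-bromo-3,5-dimethoxybenzene
Product: 5 (R)-1-(3,5-dimethoxyphenyl)tridecan-2-yl acetate, via NHPI ester 4 (not isolated)
Conditions: N-hydroxyphthalimide (1.05 equiv), DIC (1.05 equiv), DMA, rt, 2 h; then 3 (1.5 equiv), NiBr2·dme (10 mol %), dtbbpy (10 mol %), Zn dust (2.5 equiv), rt → 35 °C, 16 h
Reagents that add atoms: none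
Why: Carbodiimide esterification gives the redox-active N-acyloxyphthalimide, and nickel-catalysed decarboxylative reductive cross-electrophile coupling then joins the primary β-acetoxyalkyl radical to the aryl–Ni species; the stereocentre is β to the radical and untouched, because capture by nickel is orders of magnitude faster than a 1,2-acyloxy shift.

Step 3
Reactants: 5 (R)-1-(3,5-dimethoxyphenyl)tridecan-2-yl acetate
Product: 7 (R)-1-(5-methoxy-3,6-dioxocyclohexa-1,4-dien-1-yl)tridecan-2-yl acetate, via p-methoxyphenol 6 (not isolated)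
Conditions: MeReO3 (8 mol %), 35 % aq. H2O2 (6 equiv), AcOH, 40 °C, 4 h (stop at full consumption of 5)
Reagents that add atoms: hydrogen peroxide OO
Why: Methyltrioxorhenium/H2O2 oxidation of a methoxyarene to a p-benzoquinone, in which the Re-peroxo species hydroxylates the ring ortho to the chain and para to an OMe (more activated and less hindered than the site between the two OMe groups) and the resulting p-methoxyphenol 6 is oxidised at the para C–OMe carbon with loss of MeOH, breaking aromaticity and ring symmetry in one operation while the remote acetate-bearing stereocentre is untouched.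

Step 4
Reactants: 7 (R)-1-(5-methoxy-3,6-dioxocyclohexa-1,4-dien-1-yl)tridecan-2-yl acetate
Product: 8 (R)-1-(2,5-dihydroxy-3-methoxyphenyl)tridecan-2-yl acetate
Conditions: Na2S2O4 (3 equiv), EtOAc/H2O 1:1, rt, 15 min, under Ar; degassed work-up
Reagents that add atoms: none
Why: Dithionite reduction of a p-benzoquinone to the hydroquinone (2 e⁻/2 H⁺, restoring aromaticity) under neutral biphasic conditions that leave the secondary acetate and the stereocentre unchanged.

**Compound list**
1 | (R)-3-hydroxytetradecanoic acid | CCCCCCCCCCC[C@H](CC(=O)O)O | starting material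
2 | (R)-3-acetoxytetradecanoic acid | CCCCCCCCCCC[C@H](CC(=O)O)OC(C)=O | intermediate
3 | 1-bromo-3,5-dimethoxybenzene | COc1cc(Br)cc(OC)c1 | starting material
4 | 1,3-dioxoisoindolin-2-yl (R)-3-acetoxytetradecanoate (NHPI ester) | CCCCCCCCCCC[C@H](CC(=O)ON1C(=O)c2ccccc2C1=O)OC(C)=O | intermediate
5 | (R)-1-(3,5-dimethoxyphenyl)tridecan-2-yl acetate | CCCCCCCCCCC[C@H](Cc1cc(OC)cc(OC)c1)OC(C)=O | intermediate
6 | (R)-1-(2-hydroxy-3,5-dimethoxyphenyl)tridecan-2-yl acetate | CCCCCCCCCCC[C@H](Cc1cc(OC)cc(OC)c1O)OC(C)=O | intermediate
7 | (R)-1-(5-methoxy-3,6-dioxocyclohexa-1,4-dien-1-yl)tridecan-2-yl acetate | CCCCCCCCCCC[C@H](CC1=CC(=O)C=C(OC)C1=O)OC(C)=O | intermediate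
8 | (R)-1-(2,5-dihydroxy-3-methoxyphenyl)tridecan-2-yl acetate | CCCCCCCCCCC[C@H](Cc1cc(O)cc(OC)c1O)OC(C)=O | target

**Step count and risks**
Total steps: 4. Longest linear sequence: 4 (1 → 2 → 5 → 7 → 8); bromide 3 enters in step 2.

Most likely to fail, in order:

Step 3 (direct arene → quinone oxidation). Risks are hydroxylation between the two OMe groups (which cannot lead to the p-quinone), over-oxidation of the electron-rich methoxyquinone, and a modest yield at best. The fallback replaces direct arene oxidation by stepwise desymmetrisation; it sets out from 5 and comes back at 7. One of the two equivalent methyl ethers is cleaved with BBr3 (1.0 equiv, CH2Cl2, −78 → −20 °C, stopped at mono-demethylation; the acetate should survive at low temperature) to give (R)-1-(3-hydroxy-5-methoxyphenyl)tridecan-2-yl acetate F1. This phenol is then oxidised with Fremy's salt (KH2PO4 buffer, acetone/H2O, rt; Teuber oxidation) at the free position para to OH, which lies between the chain and the OMe, giving 7.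

Step 2 (decarboxylative arylation). Risks are slow oxidative addition of the aryl bromide relative to reduction of the NHPI ester (giving alkyl dimer or tridecan-2-yl acetate) and E1cB loss of AcOH from the activated ester. The fallback replaces the radical coupling by polar epoxide opening; it sets out from 3 and comes back at 5. Bromide 3 is converted with Mg in THF into (3,5-dimethoxyphenyl)magnesium bromide F2. Separately, commercial (R)-epichlorohydrin is opened at its ring CH2 by decylmagnesium bromide/CuI (THF, −40 °C) to (R)-1-chlorotridecan-2-ol F3, which NaOH closes to (R)-2-undecyloxirane F4. F2 opens F4 at the terminal carbon (CuI 10 mol %, THF, −30 → 0 °C) to give (R)-1-(3,5-dimethoxyphenyl)tridecan-2-ol F5 without touching the stereocentre, and Ac2O/pyridine/DMAP gives 5.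

Step 1 (acetylation of the free β-hydroxy acid). Risks are mixed-anhydride side reactions: estolide oligomers and elimination to tetradec-2-enoic acid. The fallback masks the carboxyl group first; it sets out from 1 and comes back at 2. BnBr/Cs2CO3 in DMF gives benzyl (R)-3-hydroxytetradecanoate F6, Ac2O/pyridine/DMAP gives benzyl (R)-3-acetoxytetradecanoate F7, and hydrogenolysis (H2, Pd/C, EtOAc) releases 2.

**Further compounds**
F1 | step 3 | (R)-1-(3-hydroxy-5-methoxyphenyl)tridecan-2-yl acetate | CCCCCCCCCCC[C@H](Cc1cc(O)cc(OC)c1)OC(C)=O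
F2 | step 2 | (3,5-dimethoxyphenyl)magnesium bromide | COc1cc([Mg]Br)cc(OC)c1
F3 | step 2 | (R)-1-chlorotridecan-2-ol | CCCCCCCCCCC[C@H](CCl)O
F4 | step 2 | (R)-2-undecyloxirane | CCCCCCCCCCC[C@@H]1CO1
F5 | step 2 | (R)-1-(3,5-dimethoxyphenyl)tridecan-2-ol | CCCCCCCCCCC[C@H](Cc1cc(OC)cc(OC)c1)O
F6 | step 1 | benzyl (R)-3-hydroxytetradecanoate | CCCCCCCCCCC[C@H](CC(=O)OCc1ccccc1)O
F7 | step 1 | benzyl (R)-3-acetoxytetradecanoate | CCCCCCCCCCC[C@H](CC(=O)OCc1ccccc1)OC(C)=O
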